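4 questions hang on the teal flask, in which a trace of catalyst stands over substrate turning into target: how much target is there at 6.0 d, and what is each remedy worth?

| flask | substrate | catalyst | temperature | remark | time |
|---|---|---|---|---|---|
| teal | 0.10 M | 0.05 mol% | 0 °C | the very flask that is asked about, followed so far |  |
| violet | 0.10 M | 0.05 mol% | −15 °C | run made earlier |  |
| flask | 0.10 M | 0.05 mol% | 0 °C |  | 6.0 d |

- teal (time / h: target / %): 6.00: 19.6; 15.0: 38.3; 30.0: 42.8; 50.0: 38.3; 72.0: 30.9; 96.0: 25.7
- violet (time / h: target / %): 12.0: 7.3; 30.0: 15.4; 60.0: 21.7; 96.0: 29.8; 144: 31.4; 192: 33.4

(scatter of a reading: 1 percentage point)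

- target, in percent of the substrate first charged, at 6.0 d
- the remedy with the largest gain of target, or "none" below 2 percentage points (ash / larch / oak / alder / none)
- target present, with what was taken out counted in, in percent of the substrate first charged, after ash
- target present, with what was taken out counted in, in percent of the substrate first charged, after larch

- ash: at 6.0 d raise the temperature by 10 K, then wait 6.0 d
- larch: at 6.0 d take out 90% of the target then present, then wait 6.0 d
- oak: at 6.0 d add catalyst, 50.0% of the amount charged, then wait 6.0 d
- alder: change nothing and wait 6.0 d more

- what is taken out of target is counted as made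
- what was read earlier has a scatter of 1 percentage point, one standard deviation
- steps thought possible: substrate <-> target; target + catalyst <-> isomer of the product A + catalyst; isomer of the product A + catalyst <-> isomer of the product B + catalyst
- additions bring no volume worth counting

One pair of readings looks wrong. At 96.0 h the colder violet run reads more target than the teal flask, 29.8% against 25.7%, although teal read 42.8% at 30.0 h. But the violet readings still rise up to the last one, while the teal readings fall after 30.0 h, so I reckon the falling leg of teal:

k = ln(38.3 / 25.7) / (96.0 − 50.0) = 0.00867 h⁻¹

I call this the drain constant: the pseudo-first-order fractional loss of target per hour, as read off these two teal readings, once substrate ⇌ target keeps pace. The teal readings first rise by 0.0327 h⁻¹ of the charge, while this drain takes 0.00371 h⁻¹ of the charge even at the highest reading, which is less, so I treat substrate ⇌ target as the faster process and take target as a steady share of a shrinking pool. Running the line back to zero time and forward gives: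

intercept = 59.1%

target at 6.0 d = intercept × exp(−k t) = 16.9%

On this line target is still falling at 6.0 d, so I expect waiting and extra catalyst to lose target, and I choose larch, which banks 15.3% of the charge.

The forecast gives 20.5% (18% to 23%), larch, 17.5% after ash and 32.5% after larch, reasoning that "The late flask is therefore near equilibrium", and its first figure stands above mine.

The teal flask gives 17.7% at 6.0 d against my 16.9%, with larch best at 26.3% and ash at 10.4%.

    substrate ⇌ target (K = 3.80, k = 1.20 × 10⁻⁵ s⁻¹, Ea = 81.0 kJ mol⁻¹, ΔH = −24.0 kJ mol⁻¹)
    target + catalyst ⇌ isomer of the product A + catalyst, rate k2*[catalyst]*[target] forward; the back reaction follows from the equilibrium constant (K = 1.70, k = 0.150 L mol⁻¹ s⁻¹, Ea = 53.0 kJ mol⁻¹, ΔH = −1.00 kJ mol⁻¹)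
    isomer of the product A + catalyst ⇌ isomer of the product B + catalyst, rate k3*[catalyst]*[isomer of the product A] forward; the back reaction follows from the equilibrium constant (K = 3.00, k = 0.330 L mol⁻¹ s⁻¹, Ea = 47.0 kJ mol⁻¹, ΔH = 17.0 kJ mol⁻¹)
    (constants at 0 °C)

With the step from target to isomer of the product A taken away, both ways, the teal flask holds 79.1% target at 6.0 d instead of 17.7%, so that step is the main reason for the low figure. Its rate carries [catalyst], and the neighbour flask at 0.025 M of substrate has, at the same loading, a quarter of that [catalyst]. The drain line, with k scaled by that share and the intercept held, gives:

target at 6.0 d = 43.2%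

That neighbour flask holds 44.8% target at 6.0 d.

The readings stem from a simulated flask for an exercise.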